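Readings and results were generated by integration on assumed constants, noise included.

The amounts on the table are 0.10 M of E kept cold (maple) and 0.30 M of E warmed after 6.0 min (cedar), and the next run gets whichever recipe ends with more Z.

| flask | E | G | L | J | temperature | remark | time |
|---|---|---|---|---|---|---|---|
| blue | 0.13 M (fed, over 30 min) | 0.60 M | 0.30 M | 6 mM | −32 °C | run made earlier |  |
| violet | 0.43 M (fed, over 30 min) | 0.60 M | 0.30 M | 6 mM | −16 °C | run made earlier |  |
| maple | 0.10 M (fed, over 30 min) | 0.600 M | 0.300 M | 6.0 mM |  | at −40 °C throughout | 30 min |
| cedar | 0.30 M (fed, over 30 min) | 0.600 M | 0.300 M | 6.0 mM |  | at −40 °C until 6.0 min, from then on at −10 °C | 30 min |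

| blue: time / min | blue: Z / % | violet: time / min | violet: Z / % |
|---|---|---|---|
| 4.00 | 1.3 | 0.833 | 0.7 |
| 8.00 | 4.4 | 1.33 | 0 |
| 12.0 | 6.5 | 2.00 | 0.9 |
| 15.0 | 10.7 | 2.50 | 0.6 |
| 20.0 | 14.7 | 4.00 | 1.7 |
| 25.0 | 21.3 | 6.00 | 4.7 |
| 30.0 | 26.7 | 10.0 | 7.7 |

(readings scatter by 0.5 percentage points)

- a species is counted by the E in it: one X counts as two
- what was read earlier has a scatter of 0.5 percentage points, one standard deviation
- steps that have been proposed: E + G + J -> J + Z; 2 E -> X; L + G + J -> J + D
- percentages count the whole charge, also what has not yet gone in

1. which one finishes higher in amount of Z, in percent of the E charged ("neither" within 2 percentage points) (maple / cedar / neither)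
2. amount of Z at the end, in percent of the E charged, maple
3. amount of Z at the end, in percent of the E charged, cedar

While E is fed at a rate F and [E] holds steady, E leaves by a pseudo-first-order path to Z (at given [G] and [J]) and by a path to X that is second order in [E]. The selectivity s, the share of the feed reaching Z, then makes F times s squared, divided by the share lost, a quantity that is constant at one temperature and grows with the square of [G][J].

Blue's last stretch, 20.0 min to 30.0 min, reads s = 36.0 %, which gives 8.78 × 10⁻⁴ M/min. Violet, 6.00 min to 10.0 min, reads 22.5 %, which gives 9.36 × 10⁻⁴ M/min, but that short stretch carries a scatter of 5.3 percentage points on s, so the two readings cannot show how K moves with temperature. Their mean, 9.07 × 10⁻⁴ M/min, serves here as a rough working value of the capture constant K, not as a constant shown to hold across temperature.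

Cedar's feed of 0.0100 M/min then gives s = 25.9 %, and this reckoning takes that as cedar's Z. Maple's slower feed gives 40.3 %, but that asks 6.72 turnovers of J.

Maple is therefore counted another way, from the pseudo-first-order constant κ of E to Z. Early in a feed, before X counts, Z's share of the charge grows as κ/2 times the square of the time over the dosing time, so blue's reading at 8.00 min gives κ = 0.0413 /min. This reckoning assumes, with no reading to show it, that κ falls by a factor of 2 from blue's temperature to maple's, which gives 0.0206 /min and 0.619 over the feed. With nothing lost to X, maple then ends at 25.4 % Z, or 4.24 turnovers of J, and X lowers that ceiling. Cedar's figure stands 0.50 points above the ceiling, within the margin, so the lean is to charge cedar, though this reckoning does not show a lead beyond the margin.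

The forecast holds that “warmth favours Z”, where this reckoning uses one mean K, and it gives cedar, with 22 % for maple and 27 % for cedar.

The flasks give cedar higher, maple 19.7 % and cedar 27.8 %.

    E + G + J → J + Z (k = 0.0937 /M²/s, Ea = 41.0 kJ/mol)
    2 E → X (k = 0.00432 /M/s, Ea = 59.0 kJ/mol)
    L + G + J → J + D (k = 0.0373 /M²/s, Ea = 38.0 kJ/mol)
    (constants at −40 °C)

At 30.0 min cedar's E goes 3.1 times as fast to X as to Z, a running selectivity of 24.2 %. That ratio holds at −10 °C with G at 50.2 % of its charge, so it stands on another basis than K, which was read in blue and violet at other temperatures.

A neighbour of cedar charged with 1.5 M of G raises K to 0.00567 M/min, which gives s = 52.1 %. That neighbour ends with 58.7 % of Z and 5.14 % of E left.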